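(The earlier runs and the new flask come from a simulation with made-up constants, and the scatter is random.)

The target climbed and then fell in both runs, down to 11.5% in the south-east run at 15.0 h, so I followed the electrophile that had reacted, not the target.

the same everywhere: electrophile 0.20 M
- north: nucleophile 0.59 equiv; protic impurity 0.10 M; run made earlier
- south-east: nucleophile 1.1 equiv; protic impurity 0.10 M; run made earlier
- birch: nucleophile 1.40 equiv; protic impurity 0.100 M; time 20 h
- elm: nucleophile 0.950 equiv; protic impurity 0.100 M; time 20 h

| run | time / h | electrophile / % | target / % |
|---|---|---|---|
| north | 1.00 | 94.0 | 4.3 |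
| north | 2.00 | 90.7 | 6.6 |
| north | 4.00 | 87.7 | 7.3 |
| north | 8.00 | 82.9 | 6.0 |
| north | 15.0 | 79.2 | 2.7 |
| south-east | 1.00 | 89.2 | 9.7 |
| south-east | 2.00 | 82.4 | 13.8 |
| south-east | 4.00 | 72.9 | 16.7 |
| south-east | 8.00 | 61.9 | 15.8 |
| south-east | 15.0 | 52.4 | 11.5 |

(each reading ± 0.3 percentage points)

1. part of the electrophile that has reacted at the end, birch
2. part of the electrophile that has reacted at the end, elm
3. what raising the equivalents of nucleophile from its lowest to its highest value here does to the part of the electrophile that has reacted (changes below 5 percentage points count as none) (it rises / it falls / no change)



The south-east run slowed with 52.4% of its electrophile left, though it was charged with more nucleophile than electrophile. So I suspected that the protic impurity took nucleophile, and I wrote the nucleophile's balance (in elm it is the limiting reagent). Spare nucleophile s is the nucleophile charge minus the impurity charge, in percent of the electrophile: 9.00% for north, 60.0% for south-east.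

But north had reacted 20.8% at 15.0 h, more than its s, so s is a scale, not a ceiling. The south-east rate fell to half between its last intervals, so I carried each run on to 20 h at half its last rate. That gave 22.1% for north and 51.0% for south-east. The line between them has slope 0.566, the yield on spare nucleophile: points reacted at 20 h per point of s.

Elm, with s 45.0%, came to 42.5%. Birch, with s 90.0%, beyond south-east on the line, came to 68.0%, higher by 26 percentage points.

The forecast gave 69% (63% to 75%) for birch and 42% (38% to 46%) for elm, not quite my numbers, and for the trend it rises: “More nucleophile clearly raises conversion”.

The simulation gave birch 69.3% and elm 43.0%; the trend was it rises, by 26 points.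

    electrophile + nucleophile → acid set free + target (k = 0.0120 L mol⁻¹ min⁻¹)
    nucleophile + acid set free ⇌ protonated nucleophile, settled at all times (K = 2300 L mol⁻¹)
    electrophile + target → side product (k = 0.0110 L mol⁻¹ min⁻¹)
    nucleophile + protic impurity → quenched reagent (k = 0.130 L mol⁻¹ min⁻¹)

The neighbour flask is elm with the protic impurity cut to 0.025 M, so s moved while the nucleophile charge stayed: s was 82.5%. The same line, with yield 0.566, gave 63.7%, and the neighbour flask reached 65.0%. At 20.0 h its quenched reagent stood at 0.0250 M, its protonated nucleophile at 0.0763 M and its free nucleophile at 4.59% of its own charge. In the neighbour flask side product held 49.9% of the electrophile charged, more than the 35.0% still there as electrophile.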